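**Plan**

- Labels: ring C is the oxolane (O1, C2–C5). C2 carries the central arene (ring B) and C5 a 3,4-dimethoxyphenyl group (ring D). In the side chain, C7' is the carbinol on ring A and C8' bears the oxygen bound to C4 of ring B.
- Cuts: first the ring B C4–O aryl ether bond, then O1–C2 of ring C, then C2–ring B, the C3 methyl and C4–C5. The side chain is cut at C7'–ring A.
- Forward: crotylboration of veratraldehyde, γ-lactone, C3 methylation, lactone opening and silylation, aryl ketone, carbinol, mesylate, closure of ring C (the only ring made), then ether coupling with a lactate-derived alcohol and deprotection.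
- Stereochemistry: C5 and C4 come from a catalyst-controlled syn-crotylboration and C3 from anti-alkylation of the lactone enolate. C2 comes from a matched CBS/Felkin–Anh ketone reduction followed by inversion on ring closure. C8' comes from methyl (R)-lactate and C7' from chelate-controlled aryl addition.
- Enabling feature: at C2, ring B stands cis to the C3 methyl, the less stable arrangement. The ring B carbon para to C2 carries oxygen only in the target, so a bromine held there keeps benzylic C2 too electron-poor to ionise and O1 can displace a C2 mesylate with inversion.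

Key step: step 10

Remark: metal alkoxides and borate esters that are only hydrolysed on work-up are treated as the product and carry no number; 3,4-dimethoxyphenylmagnesium bromide is taken as the commercial THF solution.

**Route**

Step 1
Reactants: 1 veratraldehyde; 2 (Z)-crotylboronic acid pinacol ester
Product: 3 (1S,2R)-1-(3,4-dimethoxyphenyl)-2-methylbut-3-en-1-ol
Conditions: (S)-TRIP [(S)-3,3'-bis(2,4,6-triisopropylphenyl)-1,1'-binaphthyl-2,2'-diyl hydrogen phosphate] (5 mol%), 4 Å MS, toluene, −30 °C; aq. NaHCO3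
Reagents that add atoms: none
Why: Chiral-phosphoric-acid-catalysed crotylboration runs through a closed six-membered chair transition state, so the Z boronate gives the syn C5/C4 pair, and the (S)-acid, bound to the boronate oxygen and the formyl hydrogen, should direct attack to the Si face of the aldehyde to set (1S,2R).

Step 2
Reactants: 3 (1S,2R)-1-(3,4-dimethoxyphenyl)-2-methylbut-3-en-1-ol
Product: 5 (1S,2R)-1-(3,4-dimethoxyphenyl)-2-methylbutane-1,4-diol, via B-alkyl-9-BBN adduct 4 (not isolated)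
Conditions: 9-BBN (2.5 equiv), THF, 0 °C → rt; then NaOH, H2O2, 0 °C → rt
Reagents that add atoms: hydrogen peroxide, OO
Why: Anti-Markovnikov hydroboration of the monosubstituted alkene by the bulky borane, followed by oxidative C–B to C–O exchange with retention, gives the primary alcohol without touching either stereocenter.

Step 3
Reactants: 5 (1S,2R)-1-(3,4-dimethoxyphenyl)-2-methylbutane-1,4-diol
Product: 7 (4R,5S)-5-(3,4-dimethoxyphenyl)-4-methyloxolan-2-one, via lactol 6 (not isolated)
Conditions: TEMPO (0.2 equiv), PhI(OAc)2 (2.5 equiv), CH2Cl2, rt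
Reagents that add atoms: none
Why: In this oxidative lactonisation of a 1,4-diol the oxoammonium species oxidises the unhindered primary alcohol first, the aldehyde is captured by the benzylic hydroxyl as a lactol and this is oxidised on to the γ-lactone, so the secondary carbinol is never exposed as a ketone.

Step 4
Reactants: 7 (4R,5S)-5-(3,4-dimethoxyphenyl)-4-methyloxolan-2-one
Product: 9 (3R,4R,5S)-5-(3,4-dimethoxyphenyl)-3,4-dimethyloxolan-2-one, via lithium enolate 8 (not isolated)
Conditions: LiN(SiMe3)2, THF, −78 °C; MeI, −78 → −40 °C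
Reagents that add atoms: iodomethane, CI
Why: Kinetic alkylation of the γ-lactone enolate should take place on the face opposite the neighbouring C4 methyl and the C5 aryl group cis to it, which sets C3 as R with the two methyl groups trans.

Step 5
Reactants: 9 (3R,4R,5S)-5-(3,4-dimethoxyphenyl)-3,4-dimethyloxolan-2-one
Product: 10 (2R,3R,4S)-4-(3,4-dimethoxyphenyl)-4-hydroxy-N-methoxy-N,2,3-trimethylbutanamide
Conditions: MeNHOMe·HCl, AlMe3, CH2Cl2, 0 °C → rt; aq. potassium sodium tartrate
Reagents that add atoms: N,O-dimethylhydroxylamine hydrochloride, CNOC.Cl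
Why: Weinreb amidation by the aluminium amide formed from AlMe3 and the amine salt opens the lactone at the acyl carbon only, so all three stereocenters are carried over unchanged.

Step 6
Reactants: 10 (2R,3R,4S)-4-(3,4-dimethoxyphenyl)-4-hydroxy-N-methoxy-N,2,3-trimethylbutanamide
Product: 11 (2R,3R,4S)-4-[(tert-butyldimethylsilyl)oxy]-4-(3,4-dimethoxyphenyl)-N-methoxy-N,2,3-trimethylbutanamide
Conditions: TBSOTf, 2,6-lutidine, CH2Cl2, −78 → 0 °C (crude 10 used at once)
Reagents that add atoms: tert-butyldimethylsilyl trifluoromethanesulfonate, CC(C)(C)[Si](C)(C)OS(=O)(=O)C(F)(F)F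
Why: Silylation with the silyl triflate is fast enough to cap the hindered benzylic hydroxyl before it can re-lactonise, and the ether keeps the C5 oxygen masked until the ring closure.

Step 7
Reactants: 12 1-bromo-4-iodo-2-methoxybenzene; 11 (2R,3R,4S)-4-[(tert-butyldimethylsilyl)oxy]-4-(3,4-dimethoxyphenyl)-N-methoxy-N,2,3-trimethylbutanamide
Product: 14 (2R,3R,4S)-1-(4-bromo-3-methoxyphenyl)-4-[(tert-butyldimethylsilyl)oxy]-4-(3,4-dimethoxyphenyl)-2,3-dimethylbutan-1-one, via aryl Grignard reagent 13 (not isolated)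
Conditions: 12, iPrMgCl·LiCl, THF, −20 °C; then 11, −20 °C → rt; aq. NH4Cl
Reagents that add atoms: none
Why: Iodine–magnesium exchange is selective for the C–I bond over C–Br, and the Weinreb ketone synthesis stops at the chelated tetrahedral adduct, which prevents over-addition and keeps the α-stereocenter from enolising before the quench.

Step 8
Reactants: 14 (2R,3R,4S)-1-(4-bromo-3-methoxyphenyl)-4-[(tert-butyldimethylsilyl)oxy]-4-(3,4-dimethoxyphenyl)-2,3-dimethylbutan-1-one
Product: 15 (1R,2R,3R,4S)-1-(4-bromo-3-methoxyphenyl)-4-[(tert-butyldimethylsilyl)oxy]-4-(3,4-dimethoxyphenyl)-2,3-dimethylbutan-1-ol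
Conditions: 2-methyl-CBS-oxazaborolidine (0.5 equiv, enantiomer chosen for the 1R configuration of 15), BH3·SMe2, THF, −20 → 0 °C; MeOH
Reagents that add atoms: none
Why: Corey–Bakshi–Shibata reduction by the chosen catalyst enantiomer, with the aryl group as the large substituent, should give the (1R) carbinol, the same face that Felkin–Anh control by the α-stereocenter favours, so reagent and substrate are matched.

Step 9
Reactants: 15 (1R,2R,3R,4S)-1-(4-bromo-3-methoxyphenyl)-4-[(tert-butyldimethylsilyl)oxy]-4-(3,4-dimethoxyphenyl)-2,3-dimethylbutan-1-ol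
Product: 16 (1R,2R,3R,4S)-1-(4-bromo-3-methoxyphenyl)-4-[(tert-butyldimethylsilyl)oxy]-4-(3,4-dimethoxyphenyl)-2,3-dimethylbutyl methanesulfonate
Conditions: Ms2O, Et3N, CH2Cl2, −20 °C; cold aqueous work-up, used without chromatography
Reagents that add atoms: methanesulfonic anhydride, CS(=O)(=O)OS(C)(=O)=O
Why: O-Sulfonylation leaves the C–O bond and hence the (1R) configuration untouched, and the anhydride is used instead of the sulfonyl chloride so that no chloride ion is present to displace the benzylic mesylate.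

Step 10
Reactants: 16 (1R,2R,3R,4S)-1-(4-bromo-3-methoxyphenyl)-4-[(tert-butyldimethylsilyl)oxy]-4-(3,4-dimethoxyphenyl)-2,3-dimethylbutyl methanesulfonate
Product: 18 (2S,3R,4R,5S)-2-(4-bromo-3-methoxyphenyl)-5-(3,4-dimethoxyphenyl)-3,4-dimethyloxolane, via tetrabutylammonium alkoxide 17 (not isolated)
Conditions: Bu4NF, THF, 0 °C → rt
Reagents that add atoms: none
Why: Fluoride cleaves the Si–O bond of 16 and the liberated C5 alkoxide 17 attacks C2 from the side opposite the departing mesylate, an intramolecular Williamson (SN2) etherification that forms O1–C2. The closest known reaction type is the base- or fluoride-triggered cyclisation of 1,4-diol monosulfonates to tetrahydrofurans with inversion at the sulfonate carbon. Ring C closes in the 5-exo-tet mode. The one new stereocenter, C2, should be fixed as S by inversion of the (1R)-mesylate, whose configuration comes from step 8, while C3, C4 and C5 are spectators because the C5–O bond is never broken. The step needs substitution with inversion to beat ionisation (which would lead to the more stable 2,3-trans ether) and E2 loss of the C3 hydrogen; the para bromine and meta methoxy of ring B disfavour a benzylic cation, the chloride-free mesylation excludes a double inversion, and the high effective molarity of a five-membered closure at 0 °C should favour the intramolecular path over fluoride acting as a base.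

Step 11
Reactants: 19 methyl (R)-lactate
Product: 20 methyl (2R)-2-(benzyloxy)propanoate
Conditions: BnOC(=NH)CCl3, TfOH (cat.), cyclohexane/CH2Cl2, rt
Reagents that add atoms: benzyl 2,2,2-trichloroacetimidate, N=C(OCc1ccccc1)C(Cl)(Cl)Cl
Why: Acid-catalysed O-benzylation with the trichloroacetimidate avoids base, so the lactate stereocenter cannot racemise.

Step 12
Reactants: 20 methyl (2R)-2-(benzyloxy)propanoate
Product: 21 (2R)-2-(benzyloxy)propanal
Conditions: iBu2AlH, CH2Cl2, −78 °C; aq. potassium sodium tartrate; used crude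
Reagents that add atoms: none
Why: Partial reduction of the ester stops at the aluminium hemiacetal at −78 °C and releases the aldehyde only on work-up, and immediate use avoids epimerisation of the α-alkoxy aldehyde.

Step 13
Reactants: 21 (2R)-2-(benzyloxy)propanal; 22 3,4-dimethoxyphenylmagnesium bromide
Product: 23 (1R,2R)-2-(benzyloxy)-1-(3,4-dimethoxyphenyl)propan-1-ol
Conditions: MgBr2·OEt2, CH2Cl2, −78 °C; then 22 (THF solution), −78 °C; aq. NH4Cl
Reagents that add atoms: none
Why: In this Cram-chelate-controlled Grignard addition magnesium bridges the aldehyde and benzyloxy oxygens and the aryl group should enter from the face of the chelate that carries hydrogen and not methyl, giving the syn (1R,2R) carbinol.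

Step 14
Reactants: 23 (1R,2R)-2-(benzyloxy)-1-(3,4-dimethoxyphenyl)propan-1-ol
Product: 24 (1R,2R)-2-(benzyloxy)-1-(3,4-dimethoxyphenyl)-1-{[2-(trimethylsilyl)ethoxy]methoxy}propane
Conditions: SEMCl, iPr2NEt, Bu4NI (cat.), CH2Cl2, 40 °C
Reagents that add atoms: 2-(trimethylsilyl)ethoxymethyl chloride, C[Si](C)(C)CCOCCl
Why: Alkylation of the benzylic hydroxyl with the chloromethyl ether gives an acetal-type ether that, unlike a silyl ether, cannot migrate to the vicinal oxygen under the basic coupling conditions and can later be removed by fluoride without acid.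

Step 15
Reactants: 24 (1R,2R)-2-(benzyloxy)-1-(3,4-dimethoxyphenyl)-1-{[2-(trimethylsilyl)ethoxy]methoxy}propane
Product: 25 (1R,2R)-1-(3,4-dimethoxyphenyl)-1-{[2-(trimethylsilyl)ethoxy]methoxy}propan-2-ol
Conditions: H2 (1 atm), 10% Pd/C, EtOAc, rt
Reagents that add atoms: none
Why: Hydrogenolysis cleaves the unhindered primary benzyl ether, while the hindered secondary benzylic acetal oxygen should react much more slowly under neutral conditions.

Step 16
Reactants: 18 (2S,3R,4R,5S)-2-(4-bromo-3-methoxyphenyl)-5-(3,4-dimethoxyphenyl)-3,4-dimethyloxolane; 25 (1R,2R)-1-(3,4-dimethoxyphenyl)-1-{[2-(trimethylsilyl)ethoxy]methoxy}propan-2-ol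
Product: 26 (2S,3R,4R,5S)-5-(3,4-dimethoxyphenyl)-2-[4-({(1R,2R)-1-(3,4-dimethoxyphenyl)-1-{[2-(trimethylsilyl)ethoxy]methoxy}propan-2-yl}oxy)-3-methoxyphenyl]-3,4-dimethyloxolane
Conditions: [Pd(C3H5)Cl]2 (2.5 mol%), RockPhos (6 mol%), Cs2CO3, toluene, 90 °C
Reagents that add atoms: none
Why: In this palladium-catalysed C–O cross-coupling (Buchwald–Hartwig etherification) zerovalent palladium inserts into the aryl–bromine bond, the alkoxide of 25 replaces bromide on divalent palladium and the bulky biaryl di-tert-butylphosphine should drive C–O reductive elimination ahead of β-hydride elimination, while the alcohol C–O bond is not involved and C8' keeps its configuration.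

Step 17
Reactants: 26 (2S,3R,4R,5S)-5-(3,4-dimethoxyphenyl)-2-[4-({(1R,2R)-1-(3,4-dimethoxyphenyl)-1-{[2-(trimethylsilyl)ethoxy]methoxy}propan-2-yl}oxy)-3-methoxyphenyl]-3,4-dimethyloxolane
Product: 27 (1R,2R)-1-(3,4-dimethoxyphenyl)-2-{4-[(2S,3R,4R,5S)-5-(3,4-dimethoxyphenyl)-3,4-dimethyloxolan-2-yl]-2-methoxyphenoxy}propan-1-ol
Conditions: Bu4NF, DMPU, 4 Å MS, 80 °C
Reagents that add atoms: none
Why: Fluoride attacks silicon and the SEM ether fragments with loss of ethene and formaldehyde, a non-acidic deprotection under which the benzylic ethers at C2 and C5 and the C7' carbinol cannot ionise.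

**Compound list**

1 | veratraldehyde (3,4-dimethoxybenzaldehyde) | COc1ccc(C=O)cc1OC | starting material
2 | (Z)-crotylboronic acid pinacol ester | C/C=C\CB1OC(C)(C)C(C)(C)O1 | starting material
3 | (1S,2R)-1-(3,4-dimethoxyphenyl)-2-methylbut-3-en-1-ol | COc1ccc([C@@H](O)[C@H](C)C=C)cc1OC | intermediate
4 | 9-[(3R,4S)-4-(3,4-dimethoxyphenyl)-4-hydroxy-3-methylbutyl]-9-borabicyclo[3.3.1]nonane | COc1ccc([C@@H](O)[C@H](C)CCB2C3CCCC2CCC3)cc1OC | intermediate
5 | (1S,2R)-1-(3,4-dimethoxyphenyl)-2-methylbutane-1,4-diol | COc1ccc([C@@H](O)[C@H](C)CCO)cc1OC | intermediate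
6 | (4R,5S)-5-(3,4-dimethoxyphenyl)-4-methyloxolan-2-ol (lactol, both C2 epimers) | COc1ccc([C@H]2OC(O)C[C@H]2C)cc1OC | intermediate
7 | (4R,5S)-5-(3,4-dimethoxyphenyl)-4-methyloxolan-2-one | COc1ccc([C@H]2OC(=O)C[C@H]2C)cc1OC | intermediate
8 | lithium (4R,5S)-5-(3,4-dimethoxyphenyl)-4-methyl-4,5-dihydrofuran-2-olate | [Li+].COc1ccc([C@H]2OC([O-])=C[C@H]2C)cc1OC | intermediate
9 | (3R,4R,5S)-5-(3,4-dimethoxyphenyl)-3,4-dimethyloxolan-2-one | COc1ccc([C@H]2OC(=O)[C@H](C)[C@H]2C)cc1OC | intermediate
10 | (2R,3R,4S)-4-(3,4-dimethoxyphenyl)-4-hydroxy-N-methoxy-N,2,3-trimethylbutanamide | CON(C)C(=O)[C@H](C)[C@@H](C)[C@H](O)c1ccc(OC)c(OC)c1 | intermediate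
11 | (2R,3R,4S)-4-[(tert-butyldimethylsilyl)oxy]-4-(3,4-dimethoxyphenyl)-N-methoxy-N,2,3-trimethylbutanamide | CON(C)C(=O)[C@H](C)[C@@H](C)[C@H](O[Si](C)(C)C(C)(C)C)c1ccc(OC)c(OC)c1 | intermediate
12 | 1-bromo-4-iodo-2-methoxybenzene | COc1cc(I)ccc1Br | starting material
13 | (4-bromo-3-methoxyphenyl)magnesium chloride (LiCl complex) | COc1cc([Mg]Cl)ccc1Br | intermediate
14 | (2R,3R,4S)-1-(4-bromo-3-methoxyphenyl)-4-[(tert-butyldimethylsilyl)oxy]-4-(3,4-dimethoxyphenyl)-2,3-dimethylbutan-1-one | COc1cc(C(=O)[C@H](C)[C@@H](C)[C@H](O[Si](C)(C)C(C)(C)C)c2ccc(OC)c(OC)c2)ccc1Br | intermediate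
15 | (1R,2R,3R,4S)-1-(4-bromo-3-methoxyphenyl)-4-[(tert-butyldimethylsilyl)oxy]-4-(3,4-dimethoxyphenyl)-2,3-dimethylbutan-1-ol | COc1cc([C@H](O)[C@H](C)[C@@H](C)[C@H](O[Si](C)(C)C(C)(C)C)c2ccc(OC)c(OC)c2)ccc1Br | intermediate
16 | (1R,2R,3R,4S)-1-(4-bromo-3-methoxyphenyl)-4-[(tert-butyldimethylsilyl)oxy]-4-(3,4-dimethoxyphenyl)-2,3-dimethylbutyl methanesulfonate | COc1cc([C@H](OS(C)(=O)=O)[C@H](C)[C@@H](C)[C@H](O[Si](C)(C)C(C)(C)C)c2ccc(OC)c(OC)c2)ccc1Br | intermediate
17 | tetrabutylammonium (1S,2R,3R,4R)-4-(4-bromo-3-methoxyphenyl)-1-(3,4-dimethoxyphenyl)-4-[(methanesulfonyl)oxy]-2,3-dimethylbutan-1-olate (16 without its silyl group) | CCCC[N+](CCCC)(CCCC)CCCC.COc1cc([C@H](OS(C)(=O)=O)[C@H](C)[C@@H](C)[C@H]([O-])c2ccc(OC)c(OC)c2)ccc1Br | intermediate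
18 | (2S,3R,4R,5S)-2-(4-bromo-3-methoxyphenyl)-5-(3,4-dimethoxyphenyl)-3,4-dimethyloxolane | COc1cc([C@H]2O[C@H](c3ccc(OC)c(OC)c3)[C@H](C)[C@H]2C)ccc1Br | intermediate
19 | methyl (R)-lactate | C[C@@H](O)C(=O)OC | starting material
20 | methyl (2R)-2-(benzyloxy)propanoate | C[C@@H](OCc1ccccc1)C(=O)OC | intermediate
21 | (2R)-2-(benzyloxy)propanal | C[C@@H](OCc1ccccc1)C=O | intermediate
22 | 3,4-dimethoxyphenylmagnesium bromide (THF solution) | COc1ccc([Mg]Br)cc1OC | starting material
23 | (1R,2R)-2-(benzyloxy)-1-(3,4-dimethoxyphenyl)propan-1-ol | COc1ccc([C@@H](O)[C@@H](C)OCc2ccccc2)cc1OC | intermediate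
24 | (1R,2R)-2-(benzyloxy)-1-(3,4-dimethoxyphenyl)-1-{[2-(trimethylsilyl)ethoxy]methoxy}propane | COc1ccc([C@@H](OCOCC[Si](C)(C)C)[C@@H](C)OCc2ccccc2)cc1OC | intermediate
25 | (1R,2R)-1-(3,4-dimethoxyphenyl)-1-{[2-(trimethylsilyl)ethoxy]methoxy}propan-2-ol | COc1ccc([C@@H](OCOCC[Si](C)(C)C)[C@@H](C)O)cc1OC | intermediate
26 | (2S,3R,4R,5S)-5-(3,4-dimethoxyphenyl)-2-[4-({(1R,2R)-1-(3,4-dimethoxyphenyl)-1-{[2-(trimethylsilyl)ethoxy]methoxy}propan-2-yl}oxy)-3-methoxyphenyl]-3,4-dimethyloxolane | COc1ccc([C@@H](OCOCC[Si](C)(C)C)[C@@H](C)Oc2ccc([C@H]3O[C@H](c4ccc(OC)c(OC)c4)[C@H](C)[C@H]3C)cc2OC)cc1OC | intermediate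
27 | (1R,2R)-1-(3,4-dimethoxyphenyl)-2-{4-[(2S,3R,4R,5S)-5-(3,4-dimethoxyphenyl)-3,4-dimethyloxolan-2-yl]-2-methoxyphenoxy}propan-1-ol | COc1ccc([C@@H](O)[C@@H](C)Oc2ccc([C@H]3O[C@H](c4ccc(OC)c(OC)c4)[C@H](C)[C@H]3C)cc2OC)cc1OC | target

**Step count**

Total step count: 17. Longest linear sequence: 12 steps (steps 1–10, then 16 and 17); steps 11–15 make the side-chain alcohol.

**Steps most likely to fail**

Step 10. Fluoride may act as a base or a nucleophile at the benzylic sulfonate before the silyl ether is cleaved, or the mesylate may ionise, so that elimination or loss of the C2 configuration competes with ring closure.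

Step 16. β-Hydride elimination from the palladium alkoxide of the hindered secondary alcohol may outrun C–O reductive elimination, consuming the bromide by hydrodebromination. The fallback sets out from 18 and builds the side chain on a phenol. Hydroxylation of the bromide (KOH, Pd2(dba)3, tBuXPhos, dioxane/H2O, 100 °C) gives 4-[(2S,3R,4R,5S)-5-(3,4-dimethoxyphenyl)-3,4-dimethyloxolan-2-yl]-2-methoxyphenol F1. A Mitsunobu reaction with ethyl (S)-lactate (PPh3, DIAD, THF) inverts the lactate carbon and gives ethyl (2R)-2-{4-[(2S,3R,4R,5S)-5-(3,4-dimethoxyphenyl)-3,4-dimethyloxolan-2-yl]-2-methoxyphenoxy}propanoate F2. MeNHOMe·HCl with iPrMgCl converts this into (2R)-2-{4-[(2S,3R,4R,5S)-5-(3,4-dimethoxyphenyl)-3,4-dimethyloxolan-2-yl]-2-methoxyphenoxy}-N-methoxy-N-methylpropanamide F3. Addition of 22 gives (2R)-1-(3,4-dimethoxyphenyl)-2-{4-[(2S,3R,4R,5S)-5-(3,4-dimethoxyphenyl)-3,4-dimethyloxolan-2-yl]-2-methoxyphenoxy}propan-1-one F4. Reduction with (R)-2-methyl-CBS-oxazaborolidine and BH3·SMe2, which should agree with the Felkin–Anh preference of the α-aryloxy ketone, sets C7' and rejoins the route at the target 27.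

Step 13. THF from the Grignard solution may compete for magnesium and weaken the chelate, or the α-alkoxy aldehyde may enolise, so that facial selectivity or enantiomeric purity is eroded. The fallback sets out from ester 20. MeNHOMe·HCl with iPrMgCl gives (2R)-2-(benzyloxy)-N-methoxy-N-methylpropanamide F5, and a single addition of 22 gives (2R)-2-(benzyloxy)-1-(3,4-dimethoxyphenyl)propan-1-one F6. Reduction under reagent control with (R)-2-methyl-CBS-oxazaborolidine and BH3·SMe2 (aryl as the large group) should set the (1R) carbinol and rejoins the route at 23.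

**Further compounds**

F1 | step 16 | 4-[(2S,3R,4R,5S)-5-(3,4-dimethoxyphenyl)-3,4-dimethyloxolan-2-yl]-2-methoxyphenol | COc1cc([C@H]2O[C@H](c3ccc(OC)c(OC)c3)[C@H](C)[C@H]2C)ccc1O
F2 | step 16 | ethyl (2R)-2-{4-[(2S,3R,4R,5S)-5-(3,4-dimethoxyphenyl)-3,4-dimethyloxolan-2-yl]-2-methoxyphenoxy}propanoate | CCOC(=O)[C@@H](C)Oc1ccc([C@H]2O[C@H](c3ccc(OC)c(OC)c3)[C@H](C)[C@H]2C)cc1OC
F3 | step 16 | (2R)-2-{4-[(2S,3R,4R,5S)-5-(3,4-dimethoxyphenyl)-3,4-dimethyloxolan-2-yl]-2-methoxyphenoxy}-N-methoxy-N-methylpropanamide | CON(C)C(=O)[C@@H](C)Oc1ccc([C@H]2O[C@H](c3ccc(OC)c(OC)c3)[C@H](C)[C@H]2C)cc1OC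
F4 | step 16 | (2R)-1-(3,4-dimethoxyphenyl)-2-{4-[(2S,3R,4R,5S)-5-(3,4-dimethoxyphenyl)-3,4-dimethyloxolan-2-yl]-2-methoxyphenoxy}propan-1-one | COc1ccc(C(=O)[C@@H](C)Oc2ccc([C@H]3O[C@H](c4ccc(OC)c(OC)c4)[C@H](C)[C@H]3C)cc2OC)cc1OC
F5 | step 13 | (2R)-2-(benzyloxy)-N-methoxy-N-methylpropanamide | CON(C)C(=O)[C@@H](C)OCc1ccccc1
F6 | step 13 | (2R)-2-(benzyloxy)-1-(3,4-dimethoxyphenyl)propan-1-one | COc1ccc(C(=O)[C@@H](C)OCc2ccccc2)cc1OC
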